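I decided to split each flask's rate into a part that needs Z and a part that does not, and to count orders from that split. A route without Z has order zero in [Z], and I assumed that the Z route brings two Z together, which gives it order two. The order of the sum is then twice the Z route's fraction of the rate. That two was my assumption, not a reading.

| flask | G | E | Z | L | time |
|---|---|---|---|---|---|
| winter | 0.0800 M | 0.0640 M | 0.00640 M |  |  |
| dawn | 0.0320 M | 0.0160 M | 0.00640 M |  |  |
| noon | 0.0800 M | 0.0640 M | 0.00320 M |  |  |
| dusk | 0.0800 M | 0.0640 M | 0.00640 M | 0.0400 M |  |
| midnight | 0.0800 M | 0.190 M | 0.00210 M |  | 68 min |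

| run | time / min | [L] / M |
|---|---|---|
| winter run | 2.7 | 0.0010 |
| winter run | 5.2 | 0 |
| winter run | 9.9 | 0.0038 |
| winter run | 19 | 0.0081 |
| winter run | 36 | 0.0199 |
| winter run | 68 | 0.0341 |
| dawn run | 2.7 | 0 |
| dawn run | 5.2 | 9 × 10⁻⁴ |
| dawn run | 9.9 | 0 |
| dawn run | 19 | 0.0020 |
| dawn run | 36 | 0.0020 |
| dawn run | 68 | 0.0045 |
| noon run | 2.7 | 0.0016 |
| noon run | 5.2 | 0.0013 |
| noon run | 9.9 | 0.0029 |
| noon run | 19 | 0.0067 |
| noon run | 36 | 0.0146 |
| noon run | 68 | 0.0305 |
| dusk run | 2.7 | 0.0434 |
| dusk run | 5.2 | 0.0480 |
| dusk run | 9.9 | 0.0532 |
| dusk run | 19 | 0.0640 |
| dusk run | 36 | 0.0764 |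
| dusk run | 68 | 0.0883 |

(scatter of a reading: 0.001 M)

- Overall: G + E -> L, with Z as catalyst.
- Constant volume, constant temperature.
- A reading of a species includes what of it is bound.
- An order is taken over about fifteen percent of the charge, up and down.

* apparent order in [Z] of the starting rate, round the charge of the winter run (the rate where two percent of its G have turned into L)
* the dawn run starts with 0.0480 M less of G and of E than the winter run, and with no L. Compared where both hold the same amount of G, once fifteen percent of what the dawn run was charged with has turned into L, is the dawn run faster, slower or alike (within a tenth)?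
* L in the midnight run at 68 min, as a share of the G charged

I began with the early part of the runs. Winter and noon differ in their Z, and their readings at 19 min and 36 min, summed, stood in the ratio 1.31, each sum with a scatter of 0.00141 M. Read as a straight power law, that ratio gives 0.395, but this is an average over the whole halving. Halving Z leaves a quarter of a two-Z route, so the ratio made that route 0.469 times the rest in winter. That gave 0.319 for φ, the Z share: the fraction of a flask's rate that runs through Z. In noon the share was 0.105, less than in winter. Round the winter charge, my order was therefore 0.638.

Next came the middle of a run. Dusk, charged with L, made 0.00136 M min⁻¹ early on, faster than the 4.26 × 10⁻⁴ M min⁻¹ of winter up to 19 min. The extra rate per amount of L was 0.0194 min⁻¹, so this is autocatalysis, and about 0.0220 M of L matches winter's early rate. Where dawn and winter hold equal G, winter holds 0.0480 M more L than dawn, whose last reading is 0.0045 M. I therefore called dawn slower.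

Then I took midnight to its end. Its Z is 0.00210 M, so scaling the two-Z route by the square of the Z ratio gave a Z share of 0.0480. Scaling winter's Z-free rate by E, and adding that share, gave a start of 9.05 × 10⁻⁴ M min⁻¹. At 0.0400 M of L, half of the G has gone, yet the L route lifts the rate to 0.00126 M min⁻¹. The mean of those two rates reaches that point at 36.9 min. G is the limiting reagent in midnight, with E charged 0.110 M above it, so from that point I treated the decay as pseudo-first-order in G, with 0.0316 min⁻¹. By 68 min that left 0.0149 M of G, so my L was 81.3% of the charge.

The forecast, reasoning that “the order in Z is weak”, gave 0.4, slower and 72%, which differs from my order and my share. The flask gave 0.73, slower and 93.4%.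

    Z + G ⇌ ZG, settled at all times (7.490 M⁻¹)
    Z + E ⇌ ZE, settled at all times (1.510 M⁻¹)
    ZG + ZE → L + 2 Z (234.6 M⁻¹ min⁻¹)
    G + E → L (0.05604 M⁻¹ min⁻¹)
    G + E + L → 2 L (5.328 M⁻² min⁻¹)

My winter order of 0.638 stood against 0.73. Taking the conversion of G + E into L out of winter raises the order to 1.6, towards the two of a pure Z route. For midnight my Z share was 0.0480, which put the weight of my reckoning on the routes without Z. Removing the conversion of G + E into L, or the conversion of G + E + L into 2 L, drops the 93.4% of midnight to 56.4% or 49.2%.

All runs were generated by integration on assumed constants.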